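A small charge of precatalyst, 0.20 mM, acts on starting material, second substrate and partner; the earlier runs below differ in their second substrate, and the flasks asked about differ in when the starting material or the partner goes in.

| flask | starting material | second substrate | partner | precatalyst | added ligand | remark | time |
|---|---|---|---|---|---|---|---|
| north-west | 0.10 M | 0.10 M | 0.095 M | 0.20 mM | 1.1 mM | run made earlier |  |
| north | 0.10 M | 0.14 M | 0.095 M | 0.20 mM | 1.1 mM | run made earlier |  |
| east | 0.10 M | 0.22 M | 0.095 M | 0.20 mM | 1.1 mM | run made earlier |  |
| ochre | 0.10 M (fed, over 25 h) | 0.100 M | 0.0950 M | 0.20 mM | 1.1 mM | all else is in the flask from the start; the feed brings no volume worth counting | 6.0 d |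
| grey | 0.10 M (fed, over 4.0 d) | 0.100 M | 0.0950 M | 0.20 mM | 1.1 mM | all else is in the flask from the start; the feed brings no volume worth counting | 6.0 d |
| blue | 0.10 M | 0.100 M | 0.0950 M | 0.20 mM | 1.1 mM | everything together at the start | 6.0 d |
| teal | 0.10 M (in portions, 3, over 4.0 d) | 0.100 M | 0.0950 M | 0.20 mM | 1.1 mM | first portion at the start, last at 4.0 d | 6.0 d |
| red | 0.10 M | 0.100 M | 0.0950 M (fed, over 4.0 d) | 0.20 mM | 1.1 mM | all else is in the flask from the start; the feed brings no volume worth counting | 6.0 d |

- north-west (time / d: target / %, starting material / %): 0.833: 10.1, 89.3; 2.00: 14.2, 85.5; 4.00: 15.0, 85.8; 6.00: 14.1, 85.4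
- north (time / d: target / %, starting material / %): 0.500: 4.4, 96.0; 1.04: 8.5, 91.5; 2.50: 9.3, 90.9; 6.00: 9.2, 90.3
- east (time / d: target / %, starting material / %): 0.833: 4.5, 95.7; 2.00: 5.7, 94.7; 4.00: 5.2, 94.3; 6.00: 5.9, 94.1

(each reading ± 0.3 percentage points)

- the numbers in the tables scatter by 0.3 percentage points (one standard deviation)

1. the flask that comes out highest in amount of target, in percent of the starting material charged, or "all alike" when all lie within 1.5 percentage points (ochre / grey / blue / teal / red / all alike)
2. target at the end, in percent of the starting material charged, ochre
3. target at the end, in percent of the starting material charged, grey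
4. target at the end, in percent of the starting material charged, blue
5. target at the end, in percent of the starting material charged, teal
6. target at the end, in percent of the starting material charged, red

In each earlier run the target climbs and then stands still. The north-west run reads a plateau of 14.4 % and has 10.1 % after 0.833 d. I call the plateau divided by the early rate the stop time 1.19 d. The same reading gives 1.13 d in the north run and 1.04 d in the east run, so I treat it as a clock of about that length.

Next I guess that the rate of target follows the starting material present; it stays a guess, for the north-west run still reads 85.4 % of it at the end. On that guess a flask makes the plateau times its mean share of starting material over the stop time. Blue repeats the north-west run, so I put it at 14.4 %. Ochre's feed ends at 25 h, inside the stop time, so its mean share is 56.2 %, which gives 8.12 %. Teal has its first portion for that whole time, which gives 4.81 %. Grey's mean share is 14.9 %, which gives 2.15 %.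

The weak link is red, since no run varies the partner and its order stands unread. First order would put red at grey's 2.15 %, and zero order at 14.4 %. I commit to their geometric mean, 5.57 %.

The forecast also says “catalyst life is a clock”. It puts blue highest, with ochre 8 %, grey 3 %, blue 14.5 %, teal 5.5 % and red 6 %. My grey and teal stand lower.

Blue comes out highest at 14.5 %, with ochre 10.5 %, red 9.12 %, teal 6.10 % and grey 3.99 %.

    second substrate + free catalyst ⇌ catalyst intermediate B (K = 1900 L mol⁻¹, k = 2900 L mol⁻¹ h⁻¹)
    partner + catalyst intermediate A → free catalyst + target (k = 940 L mol⁻¹ h⁻¹)
    precatalyst → free catalyst (k = 0.0910 h⁻¹)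
    starting material + free catalyst ⇌ catalyst intermediate A (K = 19.0 L mol⁻¹, k = 580 L mol⁻¹ h⁻¹)
    free catalyst + added ligand ⇌ idle complex, settled at all times (K = 310 L mol⁻¹)
    partner + catalyst intermediate B → free catalyst + second product (k = 630 L mol⁻¹ h⁻¹)

In blue at 6.00 d, the partner, the limiting reagent, stands at 0 %, and second product at 0.0805 M. Red fed over 4.0 d gives 9.12 %, but fed over 1.20 d, next to the stop time of 1.19 d, it gives 13.2 %.

(The readings are simulated on assumed constants.)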